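## Structural features

The target is a 3-methylidene-γ-butyrolactone (ring A) whose γ-carbon C-5 (S) carries a four-carbon chain: a CH2 group, a methyl-bearing tertiary carbinol carbon C-2′ (S), a secondary carbinol carbon C-3′ (R) and an OCH2 group bound as an aryl ether to C-7 of a coumarin (rings B and C). C-5 and C-2′ stand 1,3 to each other across the CH2 group, C-2′ and C-3′ are directly adjacent, and all three lie on an open chain with no ring to relay stereochemical information. The vicinal diol is of the unlike type, which is the result of an anti addition of two oxygen atoms to an (E)-trisubstituted alkene, the geometry that is easiest to make. Fragile groups are the exocyclic methylene lactone (a strong Michael acceptor towards alkoxides, amines and thiols), the coumarin lactone (opened by strong base), the tertiary alcohol (ionisable in strong acid) and, in the intermediates, a prenyl-type allylic aryl ether and a β,γ-unsaturated aldehyde. The real difficulty is the fully substituted carbinol C-2′, which must be set in a defined relation to both neighbours. The key step exploits the 1,3-relation between the oxygen on C-5 and C-2′: as a tert-butyl carbonate, that oxygen substituent can reach the tertiary carbon of a 2′,3′-epoxide through a six-membered ring and deliver the C-2′ oxygen with inversion, which turns the trans-epoxide of the (E)-alkene into exactly the unlike diol.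

## Logic of the disconnections

**15 ⇒ 13 (through 14).** 15 is cut at the acyl–oxygen bond of ring A, and the hydroxyl groups on C-5 and C-2′ are tied together through a carbonyl group, which gives 13 with an open ethyl acrylate. The cut is made there because the C-5 oxygen must be free of the lactone while it acts on C-2′, and the carbonate is what that event leaves behind. Nothing but a carbonate remains to be removed, so no separate protecting-group step is needed. The forward step must cleave the carbonate and close the lactone without adding a nucleophile to the methylene group; hydroxide followed by acid, through 14, meets this.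

**13 ⇒ 12.** 13 is cut at the bond between the tertiary ring carbon C-6 of the dioxanone (C-2′ of 15) and the carbonate oxygen, which leads back to the epoxide and tert-butyl carbonate of 12. The two oxygens of the diol then come from one epoxide oxygen and one carbonate oxygen, placed anti to each other by the mechanism. The tertiary-carbinol problem shrinks to a trans-epoxide plus one existing stereocentre. The forward step must attack only the tertiary carbon, with clean inversion, while the acrylate, the aryl ether and the coumarin stay out of it.

**12 ⇒ 11.** 12 is cut at both C–O bonds of the oxirane, giving 11. Two stereocentres are exchanged for one alkene geometry. The forward step needs reagent-controlled face selection on the only electron-rich C=C bond of three.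

**11 ⇒ 10.** 11 is cut at the O–C(=O) bond of the carbonate. The tert-butyl carbonate is put on only after the carbinol exists, because it would not survive organoaluminium or organochromium chemistry. The forward acylation must be faster than closure of the γ-hydroxy ester to a lactone.

**10 ⇒ 7 + 8 (through 9).** 10 is cut at the C-3–C-4 bond (C-β–C-γ). 8 then supplies C-β, C-α, the methylene carbon and the ester in one piece with the right carbon count. Joining 8 instead to a CH2X group on the carbinol carbon would give a chain one CH2 too long. The cut is convergent and creates the C-γ stereocentre in the same step. The demand is enantioface selection on an unbranched aldehyde under conditions that neither enolise it nor let the adduct lactonise; 9, the O-silylated form in which the adduct leaves the catalytic cycle, serves the second point.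

**7 ⇒ 6 ⇒ 5.** 7 is traced back to 6 by a change of oxidation state at C-1, and 6 to 5 by a silyl group on that oxygen. A β,γ-unsaturated aldehyde has to be made last and used at once, so its carbon is carried as a protected alcohol. The demand is a near-neutral oxidation.

**5 ⇒ 3 + 4.** 5 is cut at the allylic C–O(aryl) bond. An ether from a phenol of pKa about 8 and a primary allylic alcohol is the most reliable bond in the molecule, and forming it early means the allylic alcohol never needs protection. The coumarin arrives complete. The demand is direct SN2 displacement without allylic transposition.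

**3 ⇒ 1 (through 2).** 3 is cut at the C-3–CH3 bond and at the C-1–C-2 bond. Syn addition of methyl and metal to a terminal alkyne, followed by one-carbon capture of 2, defines the (E)-trisubstituted alkene in one flask from a commercial alkyne. The demand is delivery of methyl to the internal carbon and retention in the C–Al to C–C exchange.

## Other disconnections considered

**Alternative 1:** The cut goes through both carbinol C–O bonds of the diol while the chain is folded into a δ-lactone. The future OCH2 carbon is the lactone carbonyl, C-3′ and C-2′ are the ring alkene, and the γ-carbon carries a chloromethyl group that is the future C-β. This is (6R)-6-(chloromethyl)-4-methyl-5,6-dihydro-2H-pyran-2-one A2. The forward key step is an osmium-catalysed syn-dihydroxylation of A2 on the face away from the chloromethyl group, giving (3S,4S,6R)-6-(chloromethyl)-3,4-dihydroxy-4-methyloxan-2-one A1.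
- In its favour: the ring enforces the Z geometry, so a syn addition gives the unlike diol. All three stereocentres derive from one chiral-pool centre by substrate control with no chiral catalyst at all; on this point the alternative is better than the chosen plan, which needs two catalyst-controlled steps. The cycloaddition is as stereospecific as the epoxide opening of the chosen plan, so the two are equal there.
- Against it here: A2 is an electron-poor trisubstituted enoate and should be osmylated slowly. The only face-directing element is a CH2Cl group 1,3 and 1,4 to the reacting carbons on a flexible half-chair, whereas the chosen key step needs no facial bias (inversion at a defined carbon). After A1 the lactone carbonyl must be reduced to the OCH2 carbon and arylated with 4 in the presence of three other hydroxyl groups, which calls for protecting groups. The chloromethyl carbon must be bonded to the α-carbon of an acrylate, for which 8 cannot be used without inserting an extra carbon.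
- Comparison: on structure, both plans rest on the same equivalence (anti on E, syn on Z). On mechanism, both are stereospecific. On step economy, an estimated twelve to fourteen steps stand against nine.

**Alternative 2:** The cut goes through the bond from the chain CH2 to C-γ and through the bond from the ring oxygen to an acetal carbon, which is the future OCH2 carbon. The forward key step is a catalytic asymmetric hetero-Diels–Alder reaction between (1E)-1-methoxy-3-methylbuta-1,3-diene A4 and ethyl glyoxylate A5 under a chiral Lewis acid, giving ethyl (2R,6S)-6-methoxy-4-methyl-3,6-dihydro-2H-pyran-2-carboxylate A3 (cis).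
- In its favour: one catalytic step sets C-γ, which is better than the chosen plan in the number of catalyst-controlled steps. The ring again makes the alkene Z, and two cis substituents shield one face, so a later syn-dihydroxylation should be well controlled; this is at least equal to the catalyst-controlled epoxidation of the chosen plan. The starting materials are cheap.
- Against it here: A3 carries both ends at the wrong oxidation level. The acetal carbon must be unmasked and reduced to the OCH2 carbon, the ester carbon must be reduced and activated as the C-β electrophile, and the diol must be protected meanwhile. The acrylate arm then faces the same carbon-count problem as in Alternative 1.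
- Comparison: on structure, the pyran is a sound template for the stereotriad but contains none of the final rings. On mechanism, a concerted cycloaddition plus a face-selective osmylation are as dependable as the chosen sequence. On step economy it is clearly worse (about thirteen or more steps against nine), mainly through redox and protecting-group traffic.

**Alternative 3:** The cut is the C-γ–O bond, with the oxygen coming from a tert-butyl carbonate on the tertiary carbinol. The precursor is tert-butyl (2R,3S)-2-{[tert-butyl(dimethyl)silyl]oxy}-3-methyl-1-[(2-oxo-2H-chromen-7-yl)oxy]hex-5-en-3-yl carbonate A7. In the forward key step an electrophilic iodine source activates the terminal alkene, and the carbonate carbonyl oxygen closes to (4R,6S)-6-{(1R)-1-{[tert-butyl(dimethyl)silyl]oxy}-2-[(2-oxo-2H-chromen-7-yl)oxy]ethyl}-4-(iodomethyl)-6-methyl-1,3-dioxan-2-one A6, whose iodomethyl carbon is the future C-β.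
- In its favour: C-γ is relayed from C-2′ through a chair-like transition state without a second chiral catalyst, which is better than the chosen plan. The same 1,3-dioxan-2-one is formed by the same kind of carbonyl-oxygen participation, so the two are mechanistically equal in type. From A6 a terminal epoxide and the classical α-phosphono-lactone olefination would build the methylene lactone last, so no γ-hydroxy acrylate has to be kept from lactonising; here too the alternative is better.
- Against it here: A7 already contains the unlike diol. The hard problem, a tertiary carbinol anti to its neighbour, is therefore not solved by the key step but moved upstream, where it again needs a Z-alkene or an anti opening. A tert-butyl carbonate on a tertiary alcohol is hard to install. The needed isomer has the iodomethyl group cis to the oxygenated chain with the methyl group axial, and the preference between a methyl group and a branched chain on a fully substituted carbon is smaller than the usual preference against hydrogen. A silyl group must be put on and taken off.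
- Comparison: on structure, both plans use the 1,3-relation of the two oxygens. On mechanism, the chosen plan is stereospecific (inversion at a defined epoxide carbon), whereas this one is only stereoselective. On step economy, about twelve to thirteen steps stand against nine.

Key step: step 8

**Remark on the chemistry.** Joining 8 to an iodomethyl group on the carbinol carbon (radical or SN2′ allylation) would place two CH2 groups between the carbinol and the acrylate carbon and lead to the six-membered lactone homologue. The carbinol carbon is therefore generated from an aldehyde, so that 8 delivers the acrylate arm with the correct carbon count.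

**Assumption.** In step 5 the ligand antipode that directs the allyl group to the Si face of 7 is used; both antipodes are accessible, and the configuration of 10 is to be secured (MTPA esters) before step 6.

## Route

Step 1
Reactants: 1 tert-butyl(but-3-yn-1-yloxy)dimethylsilane
Product: 3 (2E)-5-{[tert-butyl(dimethyl)silyl]oxy}-3-methylpent-2-en-1-ol, via alkenylalane 2 (not isolated)
Conditions: Me3Al, Cp2ZrCl2 (25 mol%), CH2Cl2, 0 °C→rt; then (CH2O)n, 0 °C→rt; aq. potassium sodium tartrate
Reagents that add atoms: trimethylaluminium, C[Al](C)C; formaldehyde (as paraformaldehyde), C=O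
Why: Zirconium-catalysed Negishi carboalumination adds methyl and aluminium syn across the terminal alkyne with methyl on the internal carbon, so 2 should be a single (E) isomer; its C–Al bond then adds to formaldehyde with retention, which places the methyl group cis to CH2OH. The silyl ether tolerates the Lewis-acidic medium.

Step 2
Reactants: 3 (2E)-5-{[tert-butyl(dimethyl)silyl]oxy}-3-methylpent-2-en-1-ol; 4 umbelliferone (7-hydroxy-2H-chromen-2-one)
Product: 5 7-{[(2E)-5-{[tert-butyl(dimethyl)silyl]oxy}-3-methylpent-2-en-1-yl]oxy}-2H-chromen-2-one
Conditions: PPh3, DIAD, THF, 0 °C→rt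
Reagents that add atoms: none
Why: Mitsunobu etherification; the acidic 7-hydroxyl of 4 is an ideal pronucleophile and the primary allylic oxyphosphonium ion should be displaced by direct SN2 attack, leaving the alkene geometry untouched. The neutral conditions spare the coumarin lactone.

Step 3
Reactants: 5 7-{[(2E)-5-{[tert-butyl(dimethyl)silyl]oxy}-3-methylpent-2-en-1-yl]oxy}-2H-chromen-2-one
Product: 6 7-{[(2E)-5-hydroxy-3-methylpent-2-en-1-yl]oxy}-2H-chromen-2-one
Conditions: HF·pyridine, pyridine, THF, 0 °C→rt
Reagents that add atoms: none
Why: Fluoride-driven cleavage of the primary silyl ether, driven by the strong Si–F bond; the pyridine-buffered reagent is not basic enough to open the coumarin and not acidic enough to ionise the prenyl-type aryl ether.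

Step 4
Reactants: 6 7-{[(2E)-5-hydroxy-3-methylpent-2-en-1-yl]oxy}-2H-chromen-2-one
Product: 7 (3E)-3-methyl-5-[(2-oxo-2H-chromen-7-yl)oxy]pent-3-enal
Conditions: DMP, pyridine, CH2Cl2, 0 °C; crude product used at once
Reagents that add atoms: none
Why: Dess–Martin oxidation runs under near-neutral conditions, which matters because a β,γ-unsaturated aldehyde can slip into conjugation or lose the aryloxide by vinylogous elimination when acid or base is present; 7 is therefore neither stored nor chromatographed.

Step 5
Reactants: 7 (3E)-3-methyl-5-[(2-oxo-2H-chromen-7-yl)oxy]pent-3-enal; 8 ethyl 2-(bromomethyl)acrylate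
Product: 10 ethyl (4R,6E)-4-hydroxy-6-methyl-2-methylidene-8-[(2-oxo-2H-chromen-7-yl)oxy]oct-6-enoate, via silyl ether 9 (not isolated)
Conditions: CrCl2 (10 mol%), chiral 1,8-bis(oxazolin-2-yl)carbazole ligand (12 mol%), Mn powder, Me3SiCl, iPr2NEt (30 mol%), THF, 0 °C→rt; then aq. citric acid, THF, 0 °C
Reagents that add atoms: none
Why: Catalytic asymmetric Nozaki–Hiyama–Kishi-type 2-(alkoxycarbonyl)allylation: Mn keeps the chromium in the divalent state, which turns 8 into an allylchromium species that adds to the aldehyde through a closed six-membered transition state inside the tridentate ligand. Si-face attack gives the (4R) carbinol of 10, the future (S) γ-centre. In situ O-silylation to 9 releases the catalyst and blocks lactonisation until the mild acidic work-up.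

Step 6
Reactants: 10 ethyl (4R,6E)-4-hydroxy-6-methyl-2-methylidene-8-[(2-oxo-2H-chromen-7-yl)oxy]oct-6-enoate
Product: 11 ethyl (4R,6E)-4-[(tert-butoxycarbonyl)oxy]-6-methyl-2-methylidene-8-[(2-oxo-2H-chromen-7-yl)oxy]oct-6-enoate
Conditions: Boc2O, DMAP (20 mol%), CH2Cl2, 0 °C→rt
Reagents that add atoms: di-tert-butyl dicarbonate, CC(C)(C)OC(=O)OC(=O)OC(C)(C)C
Why: DMAP-catalysed acylation of the secondary alcohol through the acylpyridinium ion of Boc2O; the low temperature and the absence of a stronger base should keep the γ-hydroxy ester from closing to the lactone before it is capped. The stereocentre is not involved.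

Step 7
Reactants: 11 ethyl (4R,6E)-4-[(tert-butoxycarbonyl)oxy]-6-methyl-2-methylidene-8-[(2-oxo-2H-chromen-7-yl)oxy]oct-6-enoate
Product: 12 ethyl (4S)-4-[(tert-butoxycarbonyl)oxy]-2-methylidene-5-[(2R,3R)-2-methyl-3-{[(2-oxo-2H-chromen-7-yl)oxy]methyl}oxiran-2-yl]pentanoate
Conditions: D-fructose-derived ketone catalyst (30 mol%), KHSO5 (as 2KHSO5·KHSO4·K2SO4), K2CO3, Bu4NHSO4 (cat.), MeCN/CH2(OMe)2, aq. Na2B4O7 buffer (pH about 10.5), 0 °C
Reagents that add atoms: potassium peroxymonosulfate, [K+].[O-]S(=O)(=O)OO
Why: Shi epoxidation: the chiral dioxirane transfers oxygen through a spiro transition state to the electron-rich (E)-trisubstituted alkene only, since the acrylate and the coumarin double bonds are electron-poor. The D-fructose-derived ketone should deliver oxygen to the face that gives the (2R,3R) trans-epoxide, as with other (E)-trisubstituted alkenes, and catalyst control should override the remote C-4 centre. The change of the C-4 descriptor from R to S is only a change of CIP priorities.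

Step 8
Reactants: 12 ethyl (4S)-4-[(tert-butoxycarbonyl)oxy]-2-methylidene-5-[(2R,3R)-2-methyl-3-{[(2-oxo-2H-chromen-7-yl)oxy]methyl}oxiran-2-yl]pentanoate
Product: 13 ethyl 2-{[(4S,6S)-6-{(1R)-1-hydroxy-2-[(2-oxo-2H-chromen-7-yl)oxy]ethyl}-6-methyl-2-oxo-1,3-dioxan-4-yl]methyl}prop-2-enoate
Conditions: BF3·OEt2 (0.5 equiv), CH2Cl2, −78 °C→−40 °C; sat. aq. NaHCO3
Reagents that add atoms: none
Why: BF3 binds the epoxide oxygen and polarises the bond to the tertiary carbon, which carries positive charge best. The carbonyl oxygen of the tert-butyl carbonate, placed 1,3 to that carbon, attacks it from the rear in a 6-exo-tet closure to give a 2-tert-butoxy-1,3-dioxan-2-ylium ion, which loses isobutene, and the proton ends on the former epoxide oxygen as the free secondary hydroxyl. The closest known reaction type is the Lewis-acid-promoted cyclisation of epoxy tert-butyl carbonates to cyclic carbonates, the epoxide counterpart of iodocarbonate cyclisation. Ring closed: the 1,3-dioxan-2-one, by 6-exo attack; the 7-endo alternative at the secondary carbon is disfavoured by ring size and by the electron-withdrawing aryloxymethyl group on that carbon. New stereocentre: the tertiary carbinol carbon, formed with inversion of the (R) epoxide carbon and therefore (S); it is controlled by the epoxide configuration from step 7 and by the SN2-like course, while the secondary carbinol keeps its (R) configuration and C-4 is untouched, so the unlike diol follows from the trans-epoxide. The step needs regioselectivity (tertiary over secondary carbon), stereospecificity (no free cation) and chemoselectivity over hydride shift and over attack by the arene; the short tether, a chair-like transition state with both large substituents equatorial, the low temperature and the electron-poor coumarin ring should secure them. The acrylate ester, the aryl ether and the coumarin lactone are spectators under these conditions.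

Step 9
Reactants: 13 ethyl 2-{[(4S,6S)-6-{(1R)-1-hydroxy-2-[(2-oxo-2H-chromen-7-yl)oxy]ethyl}-6-methyl-2-oxo-1,3-dioxan-4-yl]methyl}prop-2-enoate
Product: 15 (5S)-5-{(2S,3R)-2,3-dihydroxy-2-methyl-4-[(2-oxo-2H-chromen-7-yl)oxy]butyl}-3-methylideneoxolan-2-one, via trihydroxy acid 14 (not isolated)
Conditions: LiOH, THF/H2O (3:1), 0 °C→rt, dark; then 1 M HCl to pH 1–2, rt
Reagents that add atoms: water, O
Why: Hydroxide hydrolyses the cyclic carbonate and the ethyl ester; the resulting carboxylate is a poor Michael acceptor, so the methylene group should be safe in base. On acidification the γ-hydroxy acid 14 closes to the five-membered lactone, the only strain-free ring available to the carboxyl group, and any coumarin opened to the (Z)-coumarinate re-closes. No stereocentre is touched.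

## Compound list

1 | tert-butyl(but-3-yn-1-yloxy)dimethylsilane | C#CCCO[Si](C)(C)C(C)(C)C | starting material
2 | [(1E)-4-{[tert-butyl(dimethyl)silyl]oxy}-2-methylbut-1-en-1-yl]dimethylalane | C/C(CCO[Si](C)(C)C(C)(C)C)=C\[Al](C)C | intermediate (not isolated)
3 | (2E)-5-{[tert-butyl(dimethyl)silyl]oxy}-3-methylpent-2-en-1-ol | C/C(CCO[Si](C)(C)C(C)(C)C)=C\CO | intermediate
4 | umbelliferone (7-hydroxy-2H-chromen-2-one) | Oc1ccc2ccc(=O)oc2c1 | starting material
5 | 7-{[(2E)-5-{[tert-butyl(dimethyl)silyl]oxy}-3-methylpent-2-en-1-yl]oxy}-2H-chromen-2-one | C/C(CCO[Si](C)(C)C(C)(C)C)=C\COc1ccc2ccc(=O)oc2c1 | intermediate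
6 | 7-{[(2E)-5-hydroxy-3-methylpent-2-en-1-yl]oxy}-2H-chromen-2-one | C/C(CCO)=C\COc1ccc2ccc(=O)oc2c1 | intermediate
7 | (3E)-3-methyl-5-[(2-oxo-2H-chromen-7-yl)oxy]pent-3-enal | C/C(CC=O)=C\COc1ccc2ccc(=O)oc2c1 | intermediate
8 | ethyl 2-(bromomethyl)acrylate | C=C(CBr)C(=O)OCC | starting material
9 | ethyl (4R,6E)-6-methyl-2-methylidene-8-[(2-oxo-2H-chromen-7-yl)oxy]-4-[(trimethylsilyl)oxy]oct-6-enoate | C=C(C[C@H](O[Si](C)(C)C)C/C(C)=C/COc1ccc2ccc(=O)oc2c1)C(=O)OCC | intermediate (not isolated)
10 | ethyl (4R,6E)-4-hydroxy-6-methyl-2-methylidene-8-[(2-oxo-2H-chromen-7-yl)oxy]oct-6-enoate | C=C(C[C@H](O)C/C(C)=C/COc1ccc2ccc(=O)oc2c1)C(=O)OCC | intermediate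
11 | ethyl (4R,6E)-4-[(tert-butoxycarbonyl)oxy]-6-methyl-2-methylidene-8-[(2-oxo-2H-chromen-7-yl)oxy]oct-6-enoate | C=C(C[C@H](OC(=O)OC(C)(C)C)C/C(C)=C/COc1ccc2ccc(=O)oc2c1)C(=O)OCC | intermediate
12 | ethyl (4S)-4-[(tert-butoxycarbonyl)oxy]-2-methylidene-5-[(2R,3R)-2-methyl-3-{[(2-oxo-2H-chromen-7-yl)oxy]methyl}oxiran-2-yl]pentanoate | C=C(C[C@H](OC(=O)OC(C)(C)C)C[C@@]1(C)O[C@@H]1COc1ccc2ccc(=O)oc2c1)C(=O)OCC | intermediate
13 | ethyl 2-{[(4S,6S)-6-{(1R)-1-hydroxy-2-[(2-oxo-2H-chromen-7-yl)oxy]ethyl}-6-methyl-2-oxo-1,3-dioxan-4-yl]methyl}prop-2-enoate | C=C(C[C@H]1C[C@](C)(OC(=O)O1)[C@H](O)COc1ccc2ccc(=O)oc2c1)C(=O)OCC | intermediate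
14 | (4S,6S,7R)-4,6,7-trihydroxy-6-methyl-2-methylidene-8-[(2-oxo-2H-chromen-7-yl)oxy]octanoic acid | C=C(C[C@H](O)C[C@](C)(O)[C@H](O)COc1ccc2ccc(=O)oc2c1)C(=O)O | intermediate (not isolated)
15 | (5S)-5-{(2S,3R)-2,3-dihydroxy-2-methyl-4-[(2-oxo-2H-chromen-7-yl)oxy]butyl}-3-methylideneoxolan-2-one | C=C1C[C@@H](C[C@](C)(O)[C@H](O)COc2ccc3ccc(=O)oc3c2)OC1=O | target

## Step count and least certain steps

Total number of steps: 9. Longest linear sequence: 9 steps (1 to 15); 4 and 8 enter as commercial materials.

**Step 8 (key step).**
- What may go wrong: the Lewis acid may open the epoxide to a tertiary cation faster than the carbonate oxygen traps it. Hydride shift to a carbonyl compound (Meinwald-type rearrangement), attack by the coumarin ring, or partial loss of stereospecificity would then compete. Loss of the tert-butyl group without ring closure, or migration of the carbonate to the neighbouring secondary hydroxyl, are further possibilities; the migration would be harmless for step 9.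
- Fallback (sets out from 12, returns at 15): the epoxide is opened intermolecularly with dilute HClO4 in THF/H2O, where water should attack the tertiary carbon of an aliphatic epoxide from the rear. This gives the diol carbonate ethyl (4S,6S,7R)-4-[(tert-butoxycarbonyl)oxy]-6,7-dihydroxy-6-methyl-2-methylidene-8-[(2-oxo-2H-chromen-7-yl)oxy]octanoate F1. F1 is then taken through the conditions of step 9: the tertiary alkoxide closes onto the carbonate carbonyl, the cyclic carbonate so formed is hydrolysed, and acidification should give 15.

**Step 5.**
- What may go wrong: insufficient enantioface discrimination on an unbranched aldehyde; isomerisation of the β,γ-unsaturated aldehyde into conjugation or vinylogous elimination of the aryloxide, triggered by the amine or by Lewis-acidic chromium and silicon species; premature lactonisation of the adduct.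
- Fallback (sets out from 6, returns at 10): the C–C bond is made at the alcohol oxidation level by iridium-catalysed transfer-hydrogenative 2-(alkoxycarbonyl)allylation ([Ir(cod)Cl]2, a chiral bisphosphine, 4-cyano-3-nitrobenzoic acid, Cs2CO3, ethyl 2-(acetoxymethyl)acrylate, THF, 60–80 °C), so that the aldehyde is only a transient species. The adduct is allowed to lactonise fully (catalytic TsOH) to (5R)-3-methylidene-5-{(2E)-2-methyl-4-[(2-oxo-2H-chromen-7-yl)oxy]but-2-en-1-yl}oxolan-2-one F2, a stable compound on which the enantiomeric purity can be determined. LiOH in THF/H2O opens F2 to (4R,6E)-4-hydroxy-6-methyl-2-methylidene-8-[(2-oxo-2H-chromen-7-yl)oxy]oct-6-enoic acid F3 (kept as its lithium salt), and alkylation of the carboxylate with EtI in DMF should return 10.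

**Step 7.**
- What may go wrong: the allylic aryloxy group lowers the nucleophilicity of the alkene, so slow oxygen transfer may let the ketone catalyst decay by Baeyer–Villiger oxidation and may leave facial selectivity incomplete; long exposure to the basic buffer may begin to hydrolyse the esters.
- Fallback (sets out from 11, returns at 12): reagent control is given up. 11 is epoxidised with m-CPBA (NaHCO3, CH2Cl2, 0 °C), which should attack only the electron-rich trisubstituted alkene but without facial preference. 12 is then separated by chromatography from its diastereomer ethyl (4S)-4-[(tert-butoxycarbonyl)oxy]-2-methylidene-5-[(2S,3S)-2-methyl-3-{[(2-oxo-2H-chromen-7-yl)oxy]methyl}oxiran-2-yl]pentanoate F4, with the C-4 centre serving as an internal resolving handle.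

**Step 9.**
- What may go wrong: conjugate addition of hydroxide to the methylene group before saponification; isomerisation of the opened coumarinate so that ring C does not re-close; incomplete lactonisation; loss of the very polar acid on extraction.
- Fallback (sets out from 13, returns at 15): the Michael acceptor is masked before any base is applied. Thiophenol with catalytic Et3N is added to the acrylate of 13 to give the sulfide ethyl 2-{[(4S,6S)-6-{(1R)-1-hydroxy-2-[(2-oxo-2H-chromen-7-yl)oxy]ethyl}-6-methyl-2-oxo-1,3-dioxan-4-yl]methyl}-3-(phenylsulfanyl)propanoate F5. K2CO3 in MeOH then cleaves the carbonate and closes the lactone, giving (5S)-5-{(2S,3R)-2,3-dihydroxy-2-methyl-4-[(2-oxo-2H-chromen-7-yl)oxy]butyl}-3-[(phenylsulfanyl)methyl]oxolan-2-one F6. Oxidation with NaIO4 gives the sulfoxide (5S)-5-{(2S,3R)-2,3-dihydroxy-2-methyl-4-[(2-oxo-2H-chromen-7-yl)oxy]butyl}-3-[(phenylsulfinyl)methyl]oxolan-2-one F7, and thermal syn-elimination (toluene, 90 °C, CaCO3) should regenerate the exocyclic methylene group and return 15.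

## Further compounds

F1 | step 8 | ethyl (4S,6S,7R)-4-[(tert-butoxycarbonyl)oxy]-6,7-dihydroxy-6-methyl-2-methylidene-8-[(2-oxo-2H-chromen-7-yl)oxy]octanoate | C=C(C[C@H](OC(=O)OC(C)(C)C)C[C@](C)(O)[C@H](O)COc1ccc2ccc(=O)oc2c1)C(=O)OCC
F2 | step 5 | (5R)-3-methylidene-5-{(2E)-2-methyl-4-[(2-oxo-2H-chromen-7-yl)oxy]but-2-en-1-yl}oxolan-2-one | C=C1C[C@@H](C/C(C)=C/COc2ccc3ccc(=O)oc3c2)OC1=O
F3 | step 5 | (4R,6E)-4-hydroxy-6-methyl-2-methylidene-8-[(2-oxo-2H-chromen-7-yl)oxy]oct-6-enoic acid | C=C(C[C@H](O)C/C(C)=C/COc1ccc2ccc(=O)oc2c1)C(=O)O
F4 | step 7 | ethyl (4S)-4-[(tert-butoxycarbonyl)oxy]-2-methylidene-5-[(2S,3S)-2-methyl-3-{[(2-oxo-2H-chromen-7-yl)oxy]methyl}oxiran-2-yl]pentanoate | C=C(C[C@H](OC(=O)OC(C)(C)C)C[C@]1(C)O[C@H]1COc1ccc2ccc(=O)oc2c1)C(=O)OCC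
F5 | step 9 | ethyl 2-{[(4S,6S)-6-{(1R)-1-hydroxy-2-[(2-oxo-2H-chromen-7-yl)oxy]ethyl}-6-methyl-2-oxo-1,3-dioxan-4-yl]methyl}-3-(phenylsulfanyl)propanoate (both C-2 epimers) | CCOC(=O)C(CSc1ccccc1)C[C@H]1C[C@](C)(OC(=O)O1)[C@H](O)COc1ccc2ccc(=O)oc2c1
F6 | step 9 | (5S)-5-{(2S,3R)-2,3-dihydroxy-2-methyl-4-[(2-oxo-2H-chromen-7-yl)oxy]butyl}-3-[(phenylsulfanyl)methyl]oxolan-2-one (both C-3 epimers) | c1ccccc1SCC1C[C@@H](C[C@](C)(O)[C@H](O)COc2ccc3ccc(=O)oc3c2)OC1=O
F7 | step 9 | (5S)-5-{(2S,3R)-2,3-dihydroxy-2-methyl-4-[(2-oxo-2H-chromen-7-yl)oxy]butyl}-3-[(phenylsulfinyl)methyl]oxolan-2-one (mixture at C-3 and at sulfur) | O=S(CC1C[C@@H](C[C@](C)(O)[C@H](O)COc2ccc3ccc(=O)oc3c2)OC1=O)c1ccccc1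
A1 | alternative 1 | (3S,4S,6R)-6-(chloromethyl)-3,4-dihydroxy-4-methyloxan-2-one | C[C@@]1(O)[C@H](O)C(=O)O[C@@H](CCl)C1
A2 | alternative 1 | (6R)-6-(chloromethyl)-4-methyl-5,6-dihydro-2H-pyran-2-one | CC1=CC(=O)O[C@@H](CCl)C1
A3 | alternative 2 | ethyl (2R,6S)-6-methoxy-4-methyl-3,6-dihydro-2H-pyran-2-carboxylate | CO[C@@H]1C=C(C)C[C@H](C(=O)OCC)O1
A4 | alternative 2 | (1E)-1-methoxy-3-methylbuta-1,3-diene | CO/C=C/C(C)=C
A5 | alternative 2 | ethyl glyoxylate | CCOC(=O)C=O
A6 | alternative 3 | (4R,6S)-6-{(1R)-1-{[tert-butyl(dimethyl)silyl]oxy}-2-[(2-oxo-2H-chromen-7-yl)oxy]ethyl}-4-(iodomethyl)-6-methyl-1,3-dioxan-2-one | IC[C@H]1C[C@](C)(OC(=O)O1)[C@H](O[Si](C)(C)C(C)(C)C)COc1ccc2ccc(=O)oc2c1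
A7 | alternative 3 | tert-butyl (2R,3S)-2-{[tert-butyl(dimethyl)silyl]oxy}-3-methyl-1-[(2-oxo-2H-chromen-7-yl)oxy]hex-5-en-3-yl carbonate | C=CC[C@](C)(OC(=O)OC(C)(C)C)[C@H](O[Si](C)(C)C(C)(C)C)COc1ccc2ccc(=O)oc2c1
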